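## Retrosynthetic overview

1. The target is the (1S,2R)-trans-1-aryl-1,2-dihydronaphthalene-3-carbaldehyde: C1 carries the aryl group, C2 the CH2OH, C3 the CHO, C4 is the vinylic CH; ring A is the dimethoxybenzo ring, ring B is C1–C4/C4a/C8a, ring C is the pendant 4-hydroxy-3-methoxyphenyl group.
2. The strategy rests on the enal O=CH–C3=C4(H) of ring B, joined to ring A at C4a. It is a β-chlorovinyl aldehyde without its chlorine, so C3–CHO comes from haloformylation of a 1-tetralone (carbonyl carbon = C4) and C4–C4a from acylative closure of ring B by a 4,4-diarylbutanoic acid. Both bonds are made in one flask from acid 14; ring B is the only ring formed.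
3. Acid 14 comes from one (S)-4-benzyloxazolidinone: aryl-copper 1,4-addition to the O-benzylferuloyl imide sets C1, enolate alkylation with tert-butyl bromoacetate sets C2, then LiBH4 removal of the auxiliary, OBn → OAc exchange and ester cleavage.
4. Both auxiliary-controlled steps occur anti to the auxiliary's benzyl group. For the trans series the ring that is later acylated (3,4-dimethoxyphenyl) must therefore come from the Grignard reagent, and the pendant ring from the cinnamoyl unit.
5. End game: Pd/formate hydrogenolysis of C4–Cl, then methanolysis of both acetates.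

Key step: step 8

Assumption: 1 and the Grignard solution 5 (0.5 M in THF) are taken as catalogue items, and the sense of induction in steps 2 and 3 is taken from the usual chelate models of N-acyl oxazolidinones (attack anti to the C4 benzyl group).

## Route

Step 1
Reactants: 1 (E)-3-[4-(benzyloxy)-3-methoxyphenyl]prop-2-enoic acid; 2 (S)-4-benzyl-1,3-oxazolidin-2-one
Product: 4 (4S)-4-benzyl-3-{(E)-3-[4-(benzyloxy)-3-methoxyphenyl]prop-2-enoyl}-1,3-oxazolidin-2-one, via mixed pivalic anhydride 3 (not isolated)
Conditions: PivCl, Et3N, THF, −20 °C; then LiCl, 2, −20 °C → rt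
Reagents that add atoms: none
Why: N-acylation of the LiCl-activated oxazolidinone by a mixed pivalic anhydride, in which the hindered pivaloyl carbonyl directs attack to the cinnamoyl carbonyl; no stereocentre is formed.

Step 2
Reactants: 4 (4S)-4-benzyl-3-{(E)-3-[4-(benzyloxy)-3-methoxyphenyl]prop-2-enoyl}-1,3-oxazolidin-2-one; 5 3,4-dimethoxyphenylmagnesium bromide
Product: 7 (4S)-4-benzyl-3-{(3R)-3-[4-(benzyloxy)-3-methoxyphenyl]-3-(3,4-dimethoxyphenyl)propanoyl}-1,3-oxazolidin-2-one, via bromomagnesium enolate 6 (not isolated)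
Conditions: 5 (1.5 equiv), CuBr·SMe2 (1.5 equiv), THF/Me2S, −40 °C; then 4, −40 → −15 °C; sat. aq NH4Cl
Reagents that add atoms: none
Why: Copper-mediated 1,4-addition of an aryl Grignard reagent to an N-enoyl oxazolidinone, in which the aryl copper species adds to the β-carbon of the magnesium-chelated syn-s-cis imide on the face opposite the C4 benzyl group; with the guaiacyl ring on the alkene this should set the diarylmethine centre (later C1) as 3R.

Step 3
Reactants: 7 (4S)-4-benzyl-3-{(3R)-3-[4-(benzyloxy)-3-methoxyphenyl]-3-(3,4-dimethoxyphenyl)propanoyl}-1,3-oxazolidin-2-one; 8 tert-butyl bromoacetate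
Product: 10 tert-butyl (3S,4R)-3-{[(4S)-4-benzyl-2-oxo-1,3-oxazolidin-3-yl]carbonyl}-4-[4-(benzyloxy)-3-methoxyphenyl]-4-(3,4-dimethoxyphenyl)butanoate, via sodium enolate 9 (not isolated)
Conditions: NaHMDS, THF, −78 °C; then 8, −78 → −45 °C; AcOH quench
Reagents that add atoms: none
Why: Evans alkylation, in which the chelated sodium (Z)-enolate is alkylated on the face away from the auxiliary benzyl group; this should set the α-centre (later C2) as S and give the acetate arm and the dimethoxyphenyl ring the relationship that leads to the trans-1,2 product once they are joined.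

Step 4
Reactants: 10 tert-butyl (3S,4R)-3-{[(4S)-4-benzyl-2-oxo-1,3-oxazolidin-3-yl]carbonyl}-4-[4-(benzyloxy)-3-methoxyphenyl]-4-(3,4-dimethoxyphenyl)butanoate
Product: 11 tert-butyl (3S,4R)-4-[4-(benzyloxy)-3-methoxyphenyl]-4-(3,4-dimethoxyphenyl)-3-(hydroxymethyl)butanoate
Conditions: LiBH4, H2O (1 equiv), Et2O/THF, 0 °C; pH 7 buffer
Reagents that add atoms: none
Why: Reductive cleavage of the N-acyl oxazolidinone by LiBH4, which attacks the imide carbonyl in preference to the tert-butyl ester and releases the auxiliary; no stereocentre is touched.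

Step 5
Reactants: 11 tert-butyl (3S,4R)-4-[4-(benzyloxy)-3-methoxyphenyl]-4-(3,4-dimethoxyphenyl)-3-(hydroxymethyl)butanoate
Product: 12 tert-butyl (3S,4S)-4-(3,4-dimethoxyphenyl)-4-(4-hydroxy-3-methoxyphenyl)-3-(hydroxymethyl)butanoate
Conditions: H2 (1 atm), 10% Pd/C, EtOAc, rt
Reagents that add atoms: none
Why: Hydrogenolysis of the benzyl aryl ether over Pd/C under neutral conditions that leave the tert-butyl ester and the γ-hydroxy ester alone; the C4 descriptor changes from R to S only because the free-phenol ring now ranks below the dimethoxyphenyl ring.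

Step 6
Reactants: 12 tert-butyl (3S,4S)-4-(3,4-dimethoxyphenyl)-4-(4-hydroxy-3-methoxyphenyl)-3-(hydroxymethyl)butanoate
Product: 13 tert-butyl (3S,4R)-3-(acetoxymethyl)-4-(4-acetoxy-3-methoxyphenyl)-4-(3,4-dimethoxyphenyl)butanoate
Conditions: Ac2O, pyridine, DMAP (cat.), CH2Cl2, 0 °C → rt
Reagents that add atoms: acetic anhydride CC(=O)OC(C)=O
Why: DMAP-catalysed O-acetylation of the primary alcohol and the phenol; the aryl acetate is the group that later deactivates the pendant ring, and the primary acetate blocks lactonisation.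

Step 7
Reactants: 13 tert-butyl (3S,4R)-3-(acetoxymethyl)-4-(4-acetoxy-3-methoxyphenyl)-4-(3,4-dimethoxyphenyl)butanoate
Product: 14 (3S,4R)-3-(acetoxymethyl)-4-(4-acetoxy-3-methoxyphenyl)-4-(3,4-dimethoxyphenyl)butanoic acid
Conditions: TFA/CH2Cl2 (1:3), Et3SiH, 0 °C → rt
Reagents that add atoms: none
Why: Acidolysis of the tert-butyl ester through the tert-butyl cation, which triethylsilane reduces so that the electron-rich rings are not tert-butylated; both acetates are stable to anhydrous TFA.

Step 8
Reactants: 14 (3S,4R)-3-(acetoxymethyl)-4-(4-acetoxy-3-methoxyphenyl)-4-(3,4-dimethoxyphenyl)butanoic acid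
Product: 18 (1S,2R)-2-(acetoxymethyl)-1-(4-acetoxy-3-methoxyphenyl)-4-chloro-6,7-dimethoxy-1,2-dihydronaphthalene-3-carbaldehyde, via acyl chloride 15 (not isolated), via tetralone 16 (not isolated), via chlorovinyl iminium chloride 17 (not isolated)
Conditions: POCl3 (6 equiv), DMF (1.1 equiv), ClCH2CH2Cl, 0 → 50 °C; then DMF (6 equiv), 70 °C; then ice-cold aq NaOAc
Reagents that add atoms: N,N-dimethylformamide CN(C)C=O; phosphoryl chloride O=P(Cl)(Cl)Cl; water O
Why: The first small charge of DMF gives chloroiminium salt that turns the acid into acyl chloride 15, and in the POCl3 medium the activated acyl carbon is attacked by C6 of the dimethoxyphenyl ring (para to a methoxy group, ortho to the side chain), closing ring B as tetralone 16 in a 6-exo Friedel–Crafts acylation that forms C4–C4a. After the second charge of DMF the enol of 16 attacks the chloroiminium ion at its only α-carbon (the C3–CHO bond), the activated oxygen at C4 is exchanged for chloride, and the chlorovinyl iminium salt 17 is hydrolysed to aldehyde 18 on work-up. The closest known chemistry is the intramolecular Friedel–Crafts acylation of 4-arylbutanoyl chlorides onto alkoxy-activated rings and the Vilsmeier–Haack–Arnold haloformylation of 1-tetralones, run here one after the other in one flask, with the POCl3 cyclisation of N-arylanthranilic acids to 9-chloroacridines as a model for acylative closure and C=O to C–Cl exchange by one reagent. No stereocentre is formed: C1 and C2 sit γ and β to the tetralone carbonyl, cannot enolise and should be carried through, so the trans relationship from steps 2 and 3 is kept. The step needs site selectivity between the two aryl groups on C1: each offers a position para to a methoxy group, but in the pendant ring that position is meta to an acetoxy group (σm about 0.39) instead of a methoxy group (σm about 0.12), which with the large negative ρ of acylation should make it slower by roughly two orders of magnitude (an estimate, not a measurement). Most of the DMF is held back until ring closure is complete so that the chloroiminium salt does not formylate the α-carbon of 15 before the ring is closed.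

Step 9
Reactants: 18 (1S,2R)-2-(acetoxymethyl)-1-(4-acetoxy-3-methoxyphenyl)-4-chloro-6,7-dimethoxy-1,2-dihydronaphthalene-3-carbaldehyde
Product: 19 (1S,2R)-2-(acetoxymethyl)-1-(4-acetoxy-3-methoxyphenyl)-6,7-dimethoxy-1,2-dihydronaphthalene-3-carbaldehyde
Conditions: Pd(PPh3)4 (5 mol%), HCO2H, Et3N, DMF, 60 °C
Reagents that add atoms: none
Why: Palladium-catalysed transfer hydrogenolysis of an activated vinyl chloride (oxidative addition into the C4–Cl bond of the vinylogous acid chloride, formate exchange, loss of CO2 to Pd–H, reductive elimination); formate does not reduce the enal, and no stereocentre is involved.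

Step 10
Reactants: 19 (1S,2R)-2-(acetoxymethyl)-1-(4-acetoxy-3-methoxyphenyl)-6,7-dimethoxy-1,2-dihydronaphthalene-3-carbaldehyde
Product: 20 (1S,2R)-1-(4-hydroxy-3-methoxyphenyl)-2-(hydroxymethyl)-6,7-dimethoxy-1,2-dihydronaphthalene-3-carbaldehyde
Conditions: K2CO3 (0.3 equiv), MeOH, 0 °C → rt, Ar; Amberlite IR-120 (H+)
Reagents that add atoms: none
Why: Carbonate-catalysed transesterification with methanol (Zemplén-type) removes the aryl and the primary acetate; neither C1–H nor C2–H is readily enolisable under these conditions, so the trans configuration should be kept.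

## Compound list

1 | (E)-3-[4-(benzyloxy)-3-methoxyphenyl]prop-2-enoic acid (O-benzylferulic acid) | COc1cc(/C=C/C(=O)O)ccc1OCc1ccccc1 | starting material
2 | (S)-4-benzyl-1,3-oxazolidin-2-one | O=C1N[C@@H](Cc2ccccc2)CO1 | starting material
3 | (E)-3-[4-(benzyloxy)-3-methoxyphenyl]prop-2-enoic pivalic anhydride | COc1cc(/C=C/C(=O)OC(=O)C(C)(C)C)ccc1OCc1ccccc1 | intermediate
4 | (4S)-4-benzyl-3-{(E)-3-[4-(benzyloxy)-3-methoxyphenyl]prop-2-enoyl}-1,3-oxazolidin-2-one | COc1cc(/C=C/C(=O)N2[C@@H](Cc3ccccc3)COC2=O)ccc1OCc1ccccc1 | intermediate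
5 | 3,4-dimethoxyphenylmagnesium bromide | COc1ccc([Mg]Br)cc1OC | starting material
6 | bromomagnesium (Z)-enolate of 7 | COc1cc([C@H](/C=C(\O[Mg]Br)N2[C@@H](Cc3ccccc3)COC2=O)c2ccc(OC)c(OC)c2)ccc1OCc1ccccc1 | intermediate
7 | (4S)-4-benzyl-3-{(3R)-3-[4-(benzyloxy)-3-methoxyphenyl]-3-(3,4-dimethoxyphenyl)propanoyl}-1,3-oxazolidin-2-one | COc1cc([C@H](CC(=O)N2[C@@H](Cc3ccccc3)COC2=O)c2ccc(OC)c(OC)c2)ccc1OCc1ccccc1 | intermediate
8 | tert-butyl bromoacetate | CC(C)(C)OC(=O)CBr | starting material
9 | sodium (Z)-enolate of 7 | COc1cc([C@H](/C=C(\[O-])N2[C@@H](Cc3ccccc3)COC2=O)c2ccc(OC)c(OC)c2)ccc1OCc1ccccc1.[Na+] | intermediate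
10 | tert-butyl (3S,4R)-3-{[(4S)-4-benzyl-2-oxo-1,3-oxazolidin-3-yl]carbonyl}-4-[4-(benzyloxy)-3-methoxyphenyl]-4-(3,4-dimethoxyphenyl)butanoate | COc1cc([C@H]([C@H](CC(=O)OC(C)(C)C)C(=O)N2[C@@H](Cc3ccccc3)COC2=O)c2ccc(OC)c(OC)c2)ccc1OCc1ccccc1 | intermediate
11 | tert-butyl (3S,4R)-4-[4-(benzyloxy)-3-methoxyphenyl]-4-(3,4-dimethoxyphenyl)-3-(hydroxymethyl)butanoate | COc1cc([C@H]([C@H](CC(=O)OC(C)(C)C)CO)c2ccc(OC)c(OC)c2)ccc1OCc1ccccc1 | intermediate
12 | tert-butyl (3S,4S)-4-(3,4-dimethoxyphenyl)-4-(4-hydroxy-3-methoxyphenyl)-3-(hydroxymethyl)butanoate | COc1cc([C@H]([C@H](CC(=O)OC(C)(C)C)CO)c2ccc(OC)c(OC)c2)ccc1O | intermediate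
13 | tert-butyl (3S,4R)-3-(acetoxymethyl)-4-(4-acetoxy-3-methoxyphenyl)-4-(3,4-dimethoxyphenyl)butanoate | COc1cc([C@H]([C@H](CC(=O)OC(C)(C)C)COC(C)=O)c2ccc(OC)c(OC)c2)ccc1OC(C)=O | intermediate
14 | (3S,4R)-3-(acetoxymethyl)-4-(4-acetoxy-3-methoxyphenyl)-4-(3,4-dimethoxyphenyl)butanoic acid | COc1cc([C@@H](c2ccc(OC)c(OC)c2)[C@@H](COC(C)=O)CC(=O)O)ccc1OC(C)=O | intermediate
15 | (3S,4R)-3-(acetoxymethyl)-4-(4-acetoxy-3-methoxyphenyl)-4-(3,4-dimethoxyphenyl)butanoyl chloride | COc1cc([C@@H](c2ccc(OC)c(OC)c2)[C@@H](COC(C)=O)CC(=O)Cl)ccc1OC(C)=O | intermediate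
16 | (3S,4S)-3-(acetoxymethyl)-4-(4-acetoxy-3-methoxyphenyl)-6,7-dimethoxy-3,4-dihydronaphthalen-1(2H)-one (trans) | COc1cc([C@H]2c3cc(OC)c(OC)cc3C(=O)C[C@@H]2COC(C)=O)ccc1OC(C)=O | intermediate
17 | N-{[(1S,2R)-2-(acetoxymethyl)-1-(4-acetoxy-3-methoxyphenyl)-4-chloro-6,7-dimethoxy-1,2-dihydronaphthalen-3-yl]methylidene}-N-methylmethanaminium chloride | COc1cc([C@H]2c3cc(OC)c(OC)cc3C(Cl)=C(C=[N+](C)C)[C@@H]2COC(C)=O)ccc1OC(C)=O.[Cl-] | intermediate
18 | (1S,2R)-2-(acetoxymethyl)-1-(4-acetoxy-3-methoxyphenyl)-4-chloro-6,7-dimethoxy-1,2-dihydronaphthalene-3-carbaldehyde | COc1cc([C@H]2c3cc(OC)c(OC)cc3C(Cl)=C(C=O)[C@@H]2COC(C)=O)ccc1OC(C)=O | intermediate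
19 | (1S,2R)-2-(acetoxymethyl)-1-(4-acetoxy-3-methoxyphenyl)-6,7-dimethoxy-1,2-dihydronaphthalene-3-carbaldehyde | COc1cc([C@H]2c3cc(OC)c(OC)cc3C=C(C=O)[C@@H]2COC(C)=O)ccc1OC(C)=O | intermediate
20 | (1S,2R)-1-(4-hydroxy-3-methoxyphenyl)-2-(hydroxymethyl)-6,7-dimethoxy-1,2-dihydronaphthalene-3-carbaldehyde | COc1cc([C@H]2c3cc(OC)c(OC)cc3C=C(C=O)[C@@H]2CO)ccc1O | target

## Step count and risks

Total: 10 steps. Longest linear sequence: 10 steps (from 1; compounds 2, 5 and 8 enter as purchased reagents).

**Step 8 (key step).** Three processes may go wrong. Ring closure may be slower than attack of the chloroiminium salt at the α-carbon of acyl chloride 15, which would cost the carboxyl carbon. The neighbouring acetoxymethyl group may capture the heated acyl chloride with lactone formation. Acylation may leak to the pendant acetoxy-methoxyphenyl ring. The fallback sets out from 14 and returns at 18, and it uncouples the two bond formations. Acid 14 is converted into acyl chloride 15 with oxalyl chloride and catalytic DMF and cyclised with SnCl4 in CH2Cl2 at −20 °C, that is with a strong Lewis acid, at low temperature and with no formylating agent present. Tetralone 16 is isolated and purified, and its ring-closure site is checked. Only then is it treated with POCl3/DMF at 60 °C and aqueous sodium acetate, to give 18 through 17. This detour uses only compounds of the list (F0).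

**Step 2.** The 1,4-addition to the electron-rich β-aryl enoyl imide may be slow or poorly face-selective, with attack of the Grignard reagent at the imide carbonyls. The fallback sets out from 1 and returns at 7, and it makes the benzylic centre by catalyst control. Acid 1 is esterified (MeOH, cat. H2SO4) to methyl (E)-3-[4-(benzyloxy)-3-methoxyphenyl]prop-2-enoate F1. Rh(I)/BINAP-catalysed 1,4-addition of 3,4-dimethoxyphenylboronic acid (Hayashi–Miyaura conditions, aqueous dioxane) should give methyl (3R)-3-[4-(benzyloxy)-3-methoxyphenyl]-3-(3,4-dimethoxyphenyl)propanoate F2. The ligand antipode used is the one that leads to the 3R ester, to be fixed by converting a sample into 7. Saponification with LiOH gives (3R)-3-[4-(benzyloxy)-3-methoxyphenyl]-3-(3,4-dimethoxyphenyl)propanoic acid F3, which is coupled with 2 as in step 1 to return to 7. At that stage any minor enantiomer becomes a separable diastereomer.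

**Step 4.** Hydride may attack the ring carbonyl of the hindered imide, so that the auxiliary is opened and not released, or the intermediate alkoxide may lactonise onto the tert-butyl ester. The fallback sets out from 10 and returns at 11. Hydrolytic cleavage with LiOH/H2O2 (THF/H2O, 0 °C), which is selective for the exocyclic carbonyl, gives (2S,3R)-3-[4-(benzyloxy)-3-methoxyphenyl]-2-(2-tert-butoxy-2-oxoethyl)-3-(3,4-dimethoxyphenyl)propanoic acid F4. BH3·SMe2 (THF, 0 °C) then reduces the free acid in the presence of the tert-butyl ester under non-basic conditions and should give 11 without lactonisation.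

## Further compounds

F0 | step 8 | none | none
F1 | step 2 | methyl (E)-3-[4-(benzyloxy)-3-methoxyphenyl]prop-2-enoate | COC(=O)/C=C/c1ccc(OCc2ccccc2)c(OC)c1
F2 | step 2 | methyl (3R)-3-[4-(benzyloxy)-3-methoxyphenyl]-3-(3,4-dimethoxyphenyl)propanoate | COC(=O)C[C@@H](c1ccc(OCc2ccccc2)c(OC)c1)c1ccc(OC)c(OC)c1
F3 | step 2 | (3R)-3-[4-(benzyloxy)-3-methoxyphenyl]-3-(3,4-dimethoxyphenyl)propanoic acid | OC(=O)C[C@@H](c1ccc(OCc2ccccc2)c(OC)c1)c1ccc(OC)c(OC)c1
F4 | step 4 | (2S,3R)-3-[4-(benzyloxy)-3-methoxyphenyl]-2-(2-tert-butoxy-2-oxoethyl)-3-(3,4-dimethoxyphenyl)propanoic acid | COc1cc([C@H]([C@H](CC(=O)OC(C)(C)C)C(=O)O)c2ccc(OC)c(OC)c2)ccc1OCc1ccccc1
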